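**Retrosynthetic overview**

1. α-Onocerin is C2-symmetric about the C11–C11′ bond (each half numbered as a labdane: C1–C10, C11 on C9). It is cut there, by reductive dimerization of an aldehyde followed by hydrogenation, so only one decalin has to be built; both C8=CH2 groups come last from 8-ketones (Wittig).
2. Each decalin comes from an intramolecular Diels–Alder reaction. Ring B is opened at C5–C10 and C8–C9 after adding a C6=C7 double bond, an 8-silyloxy group and a C11 aldehyde, which leads back to an acyclic (2E,8E,10E)-trienal.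
3. Enabling feature: in ring B the bonds C5–C10 and C8–C9 lie opposite each other and separate a four-carbon unit C5–C6–C7–C8 (diene) from the two-carbon unit C9–C10 (dienophile, activated through C11=O). C1–C4 of ring A form a four-atom tether that carries the only pre-set stereocentre, C3.
4. The trienal is assembled from 2,2-dimethylpent-4-enoic acid (C3–C6 and the gem-dimethyl group), MeLi (C2), propargyl bromide (C1, C10, C9), Me3Al and ClCO2Me (10-CH3, C11) and crotonaldehyde (C7, C8); C3 is set by CBS reduction.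
5. Order of ring formation: rings A and B of one half form together in step 10; the two decalins are then joined in step 11 and no further ring is made.

Key step: step 10

Remark: the target SMILES is read as each half being 3β-OH (3S), 5α-H, 9α-H, 10β-CH3. The C8 configuration drawn for 15–18 is the one expected from endo addition; it is erased in 19.

**Route**

Step 1
Reactants: 1 2,2-dimethylpent-4-enoic acid
Product: 2 3,3-dimethylhex-5-en-2-one
Conditions: MeLi (2.2 equiv), Et2O, 0 °C to rt; inverse quench into cold aq. HCl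
Reagents that add atoms: methyllithium, [Li]C
Why: Addition of methyllithium to the lithium carboxylate should stop at the dilithio gem-diolate, which gives the methyl ketone only on hydrolysis (methyl ketone synthesis from a carboxylic acid), and no stereocentre is formed.

Step 2
Reactants: 2 3,3-dimethylhex-5-en-2-one; 3 3-bromoprop-1-yne
Product: 5 4,4-dimethylnon-1-en-8-yn-5-one, via lithium enolate 4 (not isolated)
Conditions: LiN(iPr)2 (1.05 equiv), THF, −78 °C; then 3, DMPU, −78 °C to 0 °C
Reagents that add atoms: 3-bromoprop-1-yne (3), C#CCBr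
Why: The ketone has α-hydrogens only on the methyl group, so kinetic enolate formation and SN2 alkylation with the propargylic bromide (enolate alkylation) should give a single regioisomer, with no stereocentre formed.

Step 3
Reactants: 5 4,4-dimethylnon-1-en-8-yn-5-one
Product: 6 (5S)-4,4-dimethylnon-1-en-8-yn-5-ol
Conditions: (R)-2-methyl-CBS-oxazaborolidine (0.2 equiv), catecholborane (1.5 equiv), toluene, −78 °C to −30 °C; aq. NaOH work-up
Reagents that add atoms: none
Why: In the CBS reduction the tert-alkyl group acts as the large and the CH2CH2C≡CH chain as the small substituent, so the (R)-catalyst should deliver hydride to the face that gives the S carbinol (future C3), and catecholborane is chosen because it does not hydroborate the alkene or alkyne at this temperature.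

Step 4
Reactants: 6 (5S)-4,4-dimethylnon-1-en-8-yn-5-ol
Product: 7 triisopropyl{[(5S)-4,4-dimethylnon-1-en-8-yn-5-yl]oxy}silane
Conditions: iPr3SiOTf (1.3 equiv), 2,6-lutidine, CH2Cl2, 0 °C to rt
Reagents that add atoms: triisopropylsilyl triflate, CC(C)[Si](OS(=O)(=O)C(F)(F)F)(C(C)C)C(C)C
Why: O-Silylation with a silyl triflate is the standard way to protect a hindered neopentyl-type secondary alcohol, and the stereocentre is not touched.

Step 5
Reactants: 7 triisopropyl{[(5S)-4,4-dimethylnon-1-en-8-yn-5-yl]oxy}silane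
Product: 9 methyl (2E,6S)-3,7,7-trimethyl-6-[(triisopropylsilyl)oxy]deca-2,9-dienoate, via alkenylalane 8 (not isolated)
Conditions: Me3Al (2.5 equiv), Cp2ZrCl2 (0.25 equiv), CH2Cl2, 0 °C to rt; then ClCO2Me, 0 °C to rt
Reagents that add atoms: trimethylaluminium, C[Al](C)C; methyl chloroformate, COC(=O)Cl
Why: Negishi zirconium-catalysed carboalumination adds CH3 and Al syn across the terminal alkyne (CH3 to the internal carbon) and acylation of the alkenylalane proceeds with retention, which fixes the E trisubstituted alkene, while the monosubstituted alkene should react much more slowly under these conditions.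

Step 6
Reactants: 9 methyl (2E,6S)-3,7,7-trimethyl-6-[(triisopropylsilyl)oxy]deca-2,9-dienoate; 10 (E)-but-2-enal
Product: 11 methyl (2E,6S,9E)-3,7,7-trimethyl-11-oxo-6-[(triisopropylsilyl)oxy]undeca-2,9-dienoate
Conditions: second-generation Hoveyda–Grubbs catalyst RuCl2(H2IMes)(=CH–C6H4-2-OiPr) (5 mol%), 10 (5 equiv), CH2Cl2, 40 °C
Reagents that add atoms: (E)-but-2-enal (10), C/C=C/C=O
Why: Olefin cross-metathesis of the terminal alkene with an enal should give the E-enal under thermodynamic control, and the trisubstituted enoate alkene is inert to the catalyst.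

Step 7
Reactants: 11 methyl (2E,6S,9E)-3,7,7-trimethyl-11-oxo-6-[(triisopropylsilyl)oxy]undeca-2,9-dienoate
Product: 12 methyl (2E,6S,8E,10E)-11-[(tert-butyldimethylsilyl)oxy]-3,7,7-trimethyl-6-[(triisopropylsilyl)oxy]undeca-2,8,10-trienoate
Conditions: tBuMe2SiOTf (1.2 equiv), Et3N (2 equiv), CH2Cl2, −78 °C to 0 °C
Reagents that add atoms: tert-butyldimethylsilyl triflate, CC(C)(C)[Si](C)(C)OS(=O)(=O)C(F)(F)F
Why: Soft enolization of the enal (O-silylation, then γ-deprotonation by the amine) is the standard route to 1-silyloxy-1,3-dienes; the s-trans enal should give the 10E enol ether, the bulk of the quaternary carbon the 8E alkene, and the less easily enolized ester should stay untouched.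

Step 8
Reactants: 12 methyl (2E,6S,8E,10E)-11-[(tert-butyldimethylsilyl)oxy]-3,7,7-trimethyl-6-[(triisopropylsilyl)oxy]undeca-2,8,10-trienoate
Product: 13 (2E,6S,8E,10E)-11-[(tert-butyldimethylsilyl)oxy]-3,7,7-trimethyl-6-[(triisopropylsilyl)oxy]undeca-2,8,10-trien-1-ol
Conditions: iBu2AlH (2.5 equiv), CH2Cl2, −78 °C; aq. potassium sodium tartrate work-up
Reagents that add atoms: none
Why: 1,2-Reduction of the enoate to the allylic alcohol with a dialkylaluminium hydride leaves silyl ethers and the silyl dienol ether intact, and the neutral work-up protects the enol ether.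

Step 9
Reactants: 13 (2E,6S,8E,10E)-11-[(tert-butyldimethylsilyl)oxy]-3,7,7-trimethyl-6-[(triisopropylsilyl)oxy]undeca-2,8,10-trien-1-ol
Product: 14 (2E,6S,8E,10E)-11-[(tert-butyldimethylsilyl)oxy]-3,7,7-trimethyl-6-[(triisopropylsilyl)oxy]undeca-2,8,10-trienal
Conditions: MnO2 (20 equiv), CH2Cl2, rt; used at once
Reagents that add atoms: none
Why: Allylic oxidation with MnO2 is neutral and chemoselective, so the E-enal should form without loss of the acid-labile silyl dienol ether or of alkene geometry.

Step 10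
Reactants: 14 (2E,6S,8E,10E)-11-[(tert-butyldimethylsilyl)oxy]-3,7,7-trimethyl-6-[(triisopropylsilyl)oxy]undeca-2,8,10-trienal
Product: 15 8β-[(tert-butyldimethylsilyl)oxy]-3β-[(triisopropylsilyl)oxy]-12-nordrim-6-en-11-al (trans-decalin; 5α-H, 9α-H, 10β-CH3)
Conditions: Me2AlCl (1.2 equiv), CH2Cl2 (0.01 M), −78 °C to −30 °C; aq. potassium sodium tartrate work-up
Reagents that add atoms: none
Why: Me2AlCl binds the formyl oxygen and lowers the LUMO of the (E)-β,β-disubstituted enal so that it is matched with the electron-rich (E,E)-1-silyloxydiene, and the bonds C5–C10 and C8–C9 should form in one concerted, asynchronous [4+2] event in which C5–C10 leads (the stepwise limit, vinylogous Mukaiyama–Michael addition then aldol-type closure, gives the same product). The closest known reaction type is the Lewis-acid-promoted intramolecular Diels–Alder reaction of 1,7,9-decatrienes with a terminal carbonyl group on the dienophile, which gives trans-decalins. Ring B is closed as the new cyclohexene by the cycloaddition itself, and ring A is closed in the same event by the C5–C10 bond through the four-atom tether C1–C4 held in a chair. C9 and C10 are related by the E geometry of the enal (suprafacial addition puts 10-CH3 and the formyl group cis), C5 is set against C10 by the endo position of the Lewis-acid-bound formyl group with the tether anti (trans fusion, 5α-H and 10β-CH3), and C8 by the E enol ether (OTBS cis to CHO, a centre that is erased later). The absolute sense comes from C3, whose OTIPS group should sit equatorial in the chair tether to avoid 1,3-diaxial contacts with H-1 and H-5, which exposes the diene face that gives 3β-O, 5α-H and 10β-CH3. The step needs endo selectivity, π-facial selectivity and 1,4- instead of 1,2-attack on the enal; these are secured by the terminal Lewis-acid-bound E-formyl group, by the equatorial C3 substituent, and by the fact that only attack at C10 closes a six-membered ring.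

Step 11
Reactants: 15 8β-[(tert-butyldimethylsilyl)oxy]-3β-[(triisopropylsilyl)oxy]-12-nordrim-6-en-11-al (two molecules)
Product: 16 (E)-alkene dimer of 15 (C9–C11H=C11′H–C9′; each half as in 15)
Conditions: TiCl3(DME)1.5, Zn–Cu couple, DME, reflux
Reagents that add atoms: none
Why: In the McMurry coupling low-valent titanium joins two aldehyde molecules to a titanium pinacolate and deoxygenates it at reflux to the C11=C11′ alkene; homocoupling of a single enantiomer can only give the C2-symmetric product, and the alkene geometry is irrelevant because step 12 saturates it.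

Step 12
Reactants: 16 (E)-alkene dimer of 15
Product: 17 saturated dimer (C9–C11H2–C11′H2–C9′; 8β,8′β-OTBS; 3β,3′β-OTIPS; both rings B saturated)
Conditions: H2 (3 atm), PtO2, EtOAc, rt
Reagents that add atoms: none
Why: Heterogeneous hydrogenation over PtO2 should saturate the three 1,2-disubstituted alkenes (C6=C7, C6′=C7′, C11=C11′) with less risk of allylic C–O hydrogenolysis than palladium, and only CH2 groups are created, so no stereocentre is set.

Step 13
Reactants: 17 saturated dimer
Product: 18 8β,8′β-diol (3β,3′β-OTIPS retained)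
Conditions: HF·pyridine, pyridine, THF, 0 °C to rt
Reagents that add atoms: none
Why: Selective desilylation relies on the markedly faster cleavage of a secondary tert-butyldimethylsilyl ether than of a secondary triisopropylsilyl ether at a neopentyl position.

Step 14
Reactants: 18 8β,8′β-diol
Product: 19 8,8′-diketone (3β,3′β-OTIPS)
Conditions: Dess–Martin periodinane (3 equiv), CH2Cl2, rt
Reagents that add atoms: none
Why: Dess–Martin oxidation converts hindered secondary alcohols into ketones under nearly neutral conditions, and C9 and C9′ already hold the more stable equatorial side chain, so epimerization is not a concern.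

Step 15
Reactants: 19 8,8′-diketone
Product: 20 α-onocerin 3,3′-bis(triisopropylsilyl) ether
Conditions: Ph3PCH3Br (6 equiv), KOtBu (5.5 equiv), toluene, 90 °C
Reagents that add atoms: methyltriphenylphosphonium bromide, C[P+](c1ccccc1)(c1ccccc1)c1ccccc1.[Br-] (used as its ylide methylenetriphenylphosphorane, C=P(c1ccccc1)(c1ccccc1)c1ccccc1)
Why: Wittig methylenation with excess ylide at elevated temperature is the established way to turn hindered 8-oxo decalins into 8(17)-exocyclic alkenes, and the α-centres C9 and C9′ are already in their thermodynamic configuration.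

Step 16
Reactants: 20 α-onocerin 3,3′-bis(triisopropylsilyl) ether
Product: 21 α-onocerin
Conditions: Bu4NF (6 equiv), THF, 60 °C
Reagents that add atoms: none
Why: Fluoride-mediated cleavage of the two triisopropylsilyl ethers releases the 3β-hydroxyl groups, and nothing else in the molecule reacts with fluoride.

**Compound list**

1 | 2,2-dimethylpent-4-enoic acid | C=CCC(C)(C)C(=O)O | starting material
2 | 3,3-dimethylhex-5-en-2-one | CC(=O)C(C)(C)CC=C | intermediate
3 | 3-bromoprop-1-yne (propargyl bromide) | C#CCBr | starting material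
4 | lithium 3,3-dimethylhexa-1,5-dien-2-olate (not isolated) | C=C(O[Li])C(C)(C)CC=C | intermediate
5 | 4,4-dimethylnon-1-en-8-yn-5-one | C=CCC(C)(C)C(=O)CCC#C | intermediate
6 | (5S)-4,4-dimethylnon-1-en-8-yn-5-ol | C=CCC(C)(C)[C@@H](O)CCC#C | intermediate
7 | triisopropyl{[(5S)-4,4-dimethylnon-1-en-8-yn-5-yl]oxy}silane | C=CCC(C)(C)[C@@H](O[Si](C(C)C)(C(C)C)C(C)C)CCC#C | intermediate
8 | dimethyl{(1E,5S)-2,6,6-trimethyl-5-[(triisopropylsilyl)oxy]nona-1,8-dien-1-yl}alane (not isolated) | C=CCC(C)(C)[C@@H](O[Si](C(C)C)(C(C)C)C(C)C)CC/C(C)=C/[Al](C)C | intermediate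
9 | methyl (2E,6S)-3,7,7-trimethyl-6-[(triisopropylsilyl)oxy]deca-2,9-dienoate | C=CCC(C)(C)[C@@H](O[Si](C(C)C)(C(C)C)C(C)C)CC/C(C)=C/C(=O)OC | intermediate
10 | (E)-but-2-enal (crotonaldehyde) | C/C=C/C=O | starting material
11 | methyl (2E,6S,9E)-3,7,7-trimethyl-11-oxo-6-[(triisopropylsilyl)oxy]undeca-2,9-dienoate | O=C/C=C/CC(C)(C)[C@@H](O[Si](C(C)C)(C(C)C)C(C)C)CC/C(C)=C/C(=O)OC | intermediate
12 | methyl (2E,6S,8E,10E)-11-[(tert-butyldimethylsilyl)oxy]-3,7,7-trimethyl-6-[(triisopropylsilyl)oxy]undeca-2,8,10-trienoate | CC(C)(C)[Si](C)(C)O/C=C/C=C/C(C)(C)[C@@H](O[Si](C(C)C)(C(C)C)C(C)C)CC/C(C)=C/C(=O)OC | intermediate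
13 | (2E,6S,8E,10E)-11-[(tert-butyldimethylsilyl)oxy]-3,7,7-trimethyl-6-[(triisopropylsilyl)oxy]undeca-2,8,10-trien-1-ol | CC(C)(C)[Si](C)(C)O/C=C/C=C/C(C)(C)[C@@H](O[Si](C(C)C)(C(C)C)C(C)C)CC/C(C)=C/CO | intermediate
14 | (2E,6S,8E,10E)-11-[(tert-butyldimethylsilyl)oxy]-3,7,7-trimethyl-6-[(triisopropylsilyl)oxy]undeca-2,8,10-trienal | CC(C)(C)[Si](C)(C)O/C=C/C=C/C(C)(C)[C@@H](O[Si](C(C)C)(C(C)C)C(C)C)CC/C(C)=C/C=O | intermediate
15 | 8β-[(tert-butyldimethylsilyl)oxy]-3β-[(triisopropylsilyl)oxy]-12-nordrim-6-en-11-al, i.e. 2-silyloxy-5,5,8a-trimethyl-6-silyloxy-1,2,4a,5,6,7,8,8a-octahydronaphthalene-1-carbaldehyde with 5α-H, 9α-H, 10β-CH3 | CC(C)(C)[Si](C)(C)O[C@H]1C=C[C@H]2C(C)(C)[C@@H](O[Si](C(C)C)(C(C)C)C(C)C)CC[C@]2(C)[C@H]1C=O | intermediate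
16 | (E)-alkene dimer of 15: two such decalins joined C9–C11H=C11′H–C9′ | CC(C)(C)[Si](C)(C)O[C@H]1C=C[C@H]2C(C)(C)[C@@H](O[Si](C(C)C)(C(C)C)C(C)C)CC[C@]2(C)[C@H]1/C=C/[C@H]1[C@@H](O[Si](C)(C)C(C)(C)C)C=C[C@H]2C(C)(C)[C@@H](O[Si](C(C)C)(C(C)C)C(C)C)CC[C@]12C | intermediate
17 | saturated dimer: C9–C11H2–C11′H2–C9′, 8β,8′β-bis(tert-butyldimethylsilyloxy), 3β,3′β-bis(triisopropylsilyloxy), trans-decalins | CC(C)(C)[Si](C)(C)O[C@H]1CC[C@H]2C(C)(C)[C@@H](O[Si](C(C)C)(C(C)C)C(C)C)CC[C@]2(C)[C@H]1CC[C@H]1[C@@H](O[Si](C)(C)C(C)(C)C)CC[C@H]2C(C)(C)[C@@H](O[Si](C(C)C)(C(C)C)C(C)C)CC[C@]12C | intermediate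
18 | 8β,8′β-diol of 17 (3β,3′β-bis(triisopropylsilyloxy) retained) | O[C@H]1CC[C@H]2C(C)(C)[C@@H](O[Si](C(C)C)(C(C)C)C(C)C)CC[C@]2(C)[C@H]1CC[C@H]1[C@@H](O)CC[C@H]2C(C)(C)[C@@H](O[Si](C(C)C)(C(C)C)C(C)C)CC[C@]12C | intermediate
19 | 8,8′-diketone (3β,3′β-bis(triisopropylsilyloxy)) | O=C1CC[C@H]2C(C)(C)[C@@H](O[Si](C(C)C)(C(C)C)C(C)C)CC[C@]2(C)[C@H]1CC[C@H]1C(=O)CC[C@H]2C(C)(C)[C@@H](O[Si](C(C)C)(C(C)C)C(C)C)CC[C@]12C | intermediate
20 | α-onocerin 3,3′-bis(triisopropylsilyl) ether | C=C1CC[C@H]2C(C)(C)[C@@H](O[Si](C(C)C)(C(C)C)C(C)C)CC[C@]2(C)[C@H]1CC[C@H]1C(=C)CC[C@H]2C(C)(C)[C@@H](O[Si](C(C)C)(C(C)C)C(C)C)CC[C@]12C | intermediate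
21 | α-onocerin | C=C1CC[C@H]2C(C)(C)[C@@H](O)CC[C@]2(C)[C@H]1CC[C@H]1C(=C)CC[C@H]2C(C)(C)[C@@H](O)CC[C@]12C | target

**Step count and risks**

Total step count: 16. Longest linear sequence: 16 steps (1 to 21; the route is linear and the two halves are joined by homodimerization in step 11).

Steps most likely to fail:

Step 10. The C3 silyloxy group may distinguish the two chair arrangements of the tether only weakly, so that the diene adds to both faces, or the Lewis acid may desilylate the dienol ether faster than the hindered enal reacts. The fallback replaces substrate control by auxiliary control and sets out from 9.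
- Saponification (LiOH, THF/MeOH/H2O, 50 °C) should give (2E,6S)-3,7,7-trimethyl-6-[(triisopropylsilyl)oxy]deca-2,9-dienoic acid F1.
- Pivaloyl chloride and Et3N convert it into the mixed pivalic anhydride F2 (not isolated), which acylates (S)-4-benzyloxazolidin-2-one (LiCl, THF) to the N-enoyl imide F3.
- Cross-metathesis with 10 as in step 6 gives the enal imide F4, and tBuMe2SiOTf/Et3N as in step 7 gives the silyl dienol ether imide F5.
- Me2AlCl (2 equiv, CH2Cl2, −40 °C) chelates both imide carbonyls and fixes the s-cis enoyl group. The benzyl group then blocks the diene approach that the axial-OTIPS chair would use (matched with the C3 bias), and the intramolecular Diels–Alder reaction should give the cycloadduct imide F6.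
- LiBH4 (THF/MeOH, 0 °C) removes the auxiliary and gives the primary alcohol F7; Dess–Martin oxidation then returns to the route at 15.

Step 11. The hindered α-branched aldehyde may stop at the pinacol stage, or silanol may be lost by β-elimination (8-OTBS lies β to the enolizable C9–H) under the hot, Lewis-acidic conditions. The fallback forms the C11–C11′ bond between sp3 carbons and sets out from 15.
- NaBH4 (EtOH, 0 °C) gives the primary alcohol F8 (identical in constitution with F7).
- I2, PPh3 and imidazole (CH2Cl2) give the primary iodide F9.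
- Nickel-catalysed reductive homocoupling (NiCl2(dme), 4,4′-di-tert-butyl-2,2′-bipyridine, Zn, DMA, rt) joins two alkyl radicals derived from the iodide to the dimer F10, which has a saturated C11–C11′ linker and both C6=C7 alkenes.
- Hydrogenation as in step 12 returns to the route at 17.

Step 5. The terminal alkene may be carbo- or hydrometalated alongside the alkyne, or the alkenylalane may be acylated incompletely. The fallback builds the enoate by carbonyl olefination and sets out from 7.
- Gold-catalysed Markovnikov hydration of the terminal alkyne (Ph3PAuNTf2, aqueous dioxane, 60 °C) gives the methyl ketone (5S)-6,6-dimethyl-5-[(triisopropylsilyl)oxy]non-8-en-2-one F11.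
- Horner–Wadsworth–Emmons olefination with trimethyl phosphonoacetate and NaH (THF, reflux) should give mainly the 2E enoate; after chromatographic removal of the 2Z isomer this returns to the route at 9.

**Further compounds**

F1 | step 10 | (2E,6S)-3,7,7-trimethyl-6-[(triisopropylsilyl)oxy]deca-2,9-dienoic acid | C=CCC(C)(C)[C@@H](O[Si](C(C)C)(C(C)C)C(C)C)CC/C(C)=C/C(=O)O
F2 | step 10 | (2E,6S)-3,7,7-trimethyl-6-[(triisopropylsilyl)oxy]deca-2,9-dienoic pivalic anhydride | C=CCC(C)(C)[C@@H](O[Si](C(C)C)(C(C)C)C(C)C)CC/C(C)=C/C(=O)OC(=O)C(C)(C)C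
F3 | step 10 | (4S)-4-benzyl-3-{(2E,6S)-3,7,7-trimethyl-6-[(triisopropylsilyl)oxy]deca-2,9-dienoyl}oxazolidin-2-one | C=CCC(C)(C)[C@@H](O[Si](C(C)C)(C(C)C)C(C)C)CC/C(C)=C/C(=O)N1[C@@H](Cc2ccccc2)COC1=O
F4 | step 10 | (4S)-4-benzyl-3-{(2E,6S,9E)-3,7,7-trimethyl-11-oxo-6-[(triisopropylsilyl)oxy]undeca-2,9-dienoyl}oxazolidin-2-one | O=C/C=C/CC(C)(C)[C@@H](O[Si](C(C)C)(C(C)C)C(C)C)CC/C(C)=C/C(=O)N1[C@@H](Cc2ccccc2)COC1=O
F5 | step 10 | (4S)-4-benzyl-3-{(2E,6S,8E,10E)-11-[(tert-butyldimethylsilyl)oxy]-3,7,7-trimethyl-6-[(triisopropylsilyl)oxy]undeca-2,8,10-trienoyl}oxazolidin-2-one | CC(C)(C)[Si](C)(C)O/C=C/C=C/C(C)(C)[C@@H](O[Si](C(C)C)(C(C)C)C(C)C)CC/C(C)=C/C(=O)N1[C@@H](Cc2ccccc2)COC1=O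
F6 | step 10 | cycloadduct imide: 15 with C(=O)–N[(4S)-4-benzyl-2-oxooxazolidin-3-yl] in place of the formyl group | CC(C)(C)[Si](C)(C)O[C@H]1C=C[C@H]2C(C)(C)[C@@H](O[Si](C(C)C)(C(C)C)C(C)C)CC[C@]2(C)[C@H]1C(=O)N1[C@@H](Cc2ccccc2)COC1=O
F7 | step 10 | 8β-[(tert-butyldimethylsilyl)oxy]-3β-[(triisopropylsilyl)oxy]-12-nordrim-6-en-11-ol | CC(C)(C)[Si](C)(C)O[C@H]1C=C[C@H]2C(C)(C)[C@@H](O[Si](C(C)C)(C(C)C)C(C)C)CC[C@]2(C)[C@H]1CO
F8 | step 11 | 8β-[(tert-butyldimethylsilyl)oxy]-3β-[(triisopropylsilyl)oxy]-12-nordrim-6-en-11-ol | CC(C)(C)[Si](C)(C)O[C@H]1C=C[C@H]2C(C)(C)[C@@H](O[Si](C(C)C)(C(C)C)C(C)C)CC[C@]2(C)[C@H]1CO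
F9 | step 11 | 11-iodo-8β-[(tert-butyldimethylsilyl)oxy]-3β-[(triisopropylsilyl)oxy]-12-nordrim-6-ene | CC(C)(C)[Si](C)(C)O[C@H]1C=C[C@H]2C(C)(C)[C@@H](O[Si](C(C)C)(C(C)C)C(C)C)CC[C@]2(C)[C@H]1CI
F10 | step 11 | dimer with saturated C11–C11′ linker and both C6=C7 alkenes (each half as in 15) | CC(C)(C)[Si](C)(C)O[C@H]1C=C[C@H]2C(C)(C)[C@@H](O[Si](C(C)C)(C(C)C)C(C)C)CC[C@]2(C)[C@H]1CC[C@H]1[C@@H](O[Si](C)(C)C(C)(C)C)C=C[C@H]2C(C)(C)[C@@H](O[Si](C(C)C)(C(C)C)C(C)C)CC[C@]12C
F11 | step 5 | (5S)-6,6-dimethyl-5-[(triisopropylsilyl)oxy]non-8-en-2-one | C=CCC(C)(C)[C@@H](O[Si](C(C)C)(C(C)C)C(C)C)CCC(C)=O
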